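**Strategy.** The target, gallocatechin-(4α→8)-epicatechin, is cut at the C4–C8 interflavan bond; the epicatechin half is built de novo (lower-unit numbering below). Its ring C is closed by a formal [4+2] anionic annulation: a C3 acyl-anion equivalent on the CH2 arm of a fluoroarene adds to 3,4-bis(benzyloxy)benzaldehyde (C2–C3 bond) and the resulting alkoxide displaces fluoride at C8a (O1–C8a bond). The step exploits that C8a of ring A is meta to both ring-A oxygens, and that cis C2/C3 flank a ketone-level C3: the unmasked flavan-3-one is funnelled to (2R,3R) by dynamic kinetic resolution. The precursor is an open-chain 2-arylethyl dithioacetal S-oxide plus an aldehyde.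

Key step: step 5

Assumption: (+)-gallocatechin is bought as the single (2R,3S) enantiomer, and the sense of induction of the Ru catalyst in step 7 is assigned by analogy with aryl ketones (C2 side taken as the aryl-like group); the (S,S) catalyst is used instead if the antipodal alcohol forms.

Step 1
Reactants: 1 1,3,5-trifluorobenzene
Product: 2 1,3-bis(benzyloxy)-5-fluorobenzene
Conditions: BnOH (2.05 equiv), NaH, NMP, 0 → 80 °C
Reagents that add atoms: benzyl alcohol, OCc1ccccc1
Why: Twofold SNAr by benzyloxide on the electron-poor trifluoroarene should largely stop after the second substitution, because each alkoxy group introduced lowers the reactivity of the remaining C–F bond, so stoichiometry and temperature select the monofluoro diether.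

Step 2
Reactants: 2 1,3-bis(benzyloxy)-5-fluorobenzene
Product: 3 2,4-bis(benzyloxy)-6-fluorobenzaldehyde
Conditions: n-BuLi, THF, −78 °C; DMF, −78 °C; H2O
Reagents that add atoms: N,N-dimethylformamide, CN(C)C=O
Why: Directed ortho-lithiation at −78 °C takes the most acidic ring proton, the one flanked by fluorine and a benzyloxy group, and the aryllithium (kept cold to avoid loss of LiF) is formylated by DMF (Bouveault formylation), which places CHO on the future C4a between the future C8a–F and C5–OBn.

Step 3
Reactants: 3 2,4-bis(benzyloxy)-6-fluorobenzaldehyde; 4 methyl methylthiomethyl sulfoxide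
Product: 5 (E)-1,5-bis(benzyloxy)-3-fluoro-2-[2-(methylsulfinyl)-2-(methylthio)ethenyl]benzene
Conditions: benzyltrimethylammonium hydroxide (40% in MeOH, cat.), THF, reflux
Reagents that add atoms: none
Why: Knoevenagel-type condensation of the sulfinyl-stabilised carbanion of 4 with the aromatic aldehyde and loss of water gives the ketene dithioacetal S-oxide, which brings in the future C3 at the ketone oxidation level (the alkene geometry has no consequence).

Step 4
Reactants: 5 (E)-1,5-bis(benzyloxy)-3-fluoro-2-[2-(methylsulfinyl)-2-(methylthio)ethenyl]benzene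
Product: 6 1,5-bis(benzyloxy)-3-fluoro-2-[2-(methylsulfinyl)-2-(methylthio)ethyl]benzene (diastereomer mixture)
Conditions: NaBH4, EtOH, 0 °C → rt
Reagents that add atoms: none
Why: The sulfinyl group makes the alkene a Michael acceptor, so borohydride adds hydride to the benzylic carbon (conjugate reduction) and the sulfinyl carbanion is protonated by ethanol, leaving the sulfoxide and the C–F bond untouched.

Step 5
Reactants: 6 1,5-bis(benzyloxy)-3-fluoro-2-[2-(methylsulfinyl)-2-(methylthio)ethyl]benzene; 7 3,4-bis(benzyloxy)benzaldehyde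
Product: 10 5,7-bis(benzyloxy)-2-[3,4-bis(benzyloxy)phenyl]-3-(methylsulfinyl)-3-(methylthio)chromane (racemic diastereomer mixture), via potassium carbanion 8 (not isolated), via potassium alkoxide adduct 9 (not isolated)
Conditions: KH (1.05 equiv), THF, 0 °C → rt; 7, −40 °C; then 18-crown-6, DMPU, 50–60 °C
Reagents that add atoms: none
Why: KH removes the doubly sulfur-stabilised methine proton of 6, carbanion 8 adds to the non-enolisable aldehyde 7 (C2–C3), and on warming with 18-crown-6 the potassium alkoxide 9 attacks C8a ipso to fluorine through a Meisenheimer intermediate and expels fluoride (O1–C8a), a formal [4+2] annulation of the aldehyde C=O onto a C3-nucleophile/C8a-electrophile 1,4-dipole. The closest known reaction types are the addition of alkylated methyl methylthiomethyl sulfoxide anions to aldehydes (acyl-anion chemistry) and the intramolecular SNAr etherification of 3,5-dialkoxyfluoroarenes by alkoxides. Ring C closes in a 6-exo-trig-type addition–elimination at C8a, the only sp2 carbon carrying a leaving group, and the two benzyloxy groups, being meta to C8a, do not deactivate it. C2 (and the transient C3 and sulfur centres) form without control on purpose, since C3 is returned to a carbonyl in step 6 and C2 is then equilibrated and fixed by the dynamic kinetic resolution of step 7, so every diastereomer of 10 is usable. The step needs O-arylation by the C2 alkoxide only; the substrate secures this because C3 carries neither an oxygen nucleophile nor an enolisable carbonyl (which would close a five-membered benzofuran ring instead), and because reversible retro-addition from 9 is drained by the irreversible loss of fluoride.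

Step 6
Reactants: 10 5,7-bis(benzyloxy)-2-[3,4-bis(benzyloxy)phenyl]-3-(methylsulfinyl)-3-(methylthio)chromane
Product: 11 rac-5,7-bis(benzyloxy)-2-[3,4-bis(benzyloxy)phenyl]chroman-3-one
Conditions: 9 M H2SO4 (cat.), THF/H2O, rt
Reagents that add atoms: water, O
Why: Acid-promoted loss of methanesulfenic acid gives a thionium ion at C3 that is trapped by water and collapses to the ketone (hydrolysis of a dithioacetal S-oxide), while the benzyl aryl ethers are stable to dilute acid at room temperature.

Step 7
Reactants: 11 rac-5,7-bis(benzyloxy)-2-[3,4-bis(benzyloxy)phenyl]chroman-3-one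
Product: 12 (2R,3R)-5,7-bis(benzyloxy)-2-[3,4-bis(benzyloxy)phenyl]chroman-3-ol (5,7,3',4'-tetra-O-benzyl-(−)-epicatechin)
Conditions: RuCl[(R,R)-TsDPEN](p-cymene) (2 mol %), HCO2H (3 equiv), Et3N (6 equiv), DMF, 40 °C
Reagents that add atoms: none
Why: Noyori–Ikariya asymmetric transfer hydrogenation under dynamic kinetic resolution, in which triethylamine enolises the ketone towards C2 (benzylic, alpha to O1 and to C=O) so that the two enantiomers interconvert, the chiral Ru–H complex should reduce the (2R)-ketone faster, and hydride enters C3 anti to the C2 aryl group to give the cis (2R,3R) alcohol.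

Step 8
Reactants: 13 (+)-gallocatechin
Product: 14 (2R,3S)-5,7-bis(benzyloxy)-2-[3,4,5-tris(benzyloxy)phenyl]chroman-3-ol
Conditions: BnBr (5.5 equiv), K2CO3, DMF, 0 °C → rt, Ar
Reagents that add atoms: benzyl bromide, BrCc1ccccc1
Why: Williamson ether synthesis on the five phenolic OH groups only, since carbonate does not deprotonate the secondary C3 alcohol, and working cold under argon limits base-mediated C2 epimerisation and oxidation of the pyrogallol ring.

Step 9
Reactants: 14 (2R,3S)-5,7-bis(benzyloxy)-2-[3,4,5-tris(benzyloxy)phenyl]chroman-3-ol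
Product: 15 (2R,3S,4S)-5,7-bis(benzyloxy)-4-(2-ethoxyethoxy)-2-[3,4,5-tris(benzyloxy)phenyl]chroman-3-ol
Conditions: DDQ (2 equiv), 2-ethoxyethanol, CH2Cl2, rt
Reagents that add atoms: 2-ethoxyethanol, CCOCCO
Why: DDQ abstracts hydride from C4, which is benzylic and ortho/para to the ring-A ether oxygens, and the quinone-methide-type cation is captured by 2-ethoxyethanol (oxidative benzylic etherification), expected mainly cis to the C3 hydroxyl, to install a C4 leaving group whose configuration is erased in the next step.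

Step 10
Reactants: 15 (2R,3S,4S)-5,7-bis(benzyloxy)-4-(2-ethoxyethoxy)-2-[3,4,5-tris(benzyloxy)phenyl]chroman-3-ol; 12 5,7,3',4'-tetra-O-benzyl-(−)-epicatechin
Product: 16 nona-O-benzyl gallocatechin-(4α→8)-epicatechin (upper unit 2R,3S,4S; lower unit 2R,3R; both C3 hydroxyls free)
Conditions: TMSOTf (cat.), CH2Cl2, −78 °C; 12 in excess (3 equiv, surplus recovered)
Reagents that add atoms: none
Why: TMSOTf ionises the C4 ether to the ring-A-stabilised benzylic cation, which is attacked by C8 of 12 (the more nucleophilic ring-A position of a benzylated flavan-3-ol, with excess nucleophile suppressing oligomers) anti to the C3 hydroxyl of the 2,3-trans unit in a Friedel–Crafts alkylation that sets C4 as S (3,4-trans, 4α).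

Step 11
Reactants: 16 nona-O-benzyl gallocatechin-(4α→8)-epicatechin
Product: 17 gallocatechin-(4α→8)-epicatechin (target)
Conditions: H2 (1 atm), Pd(OH)2/C, THF/MeOH/H2O, rt
Reagents that add atoms: none
Why: Hydrogenolysis of the nine benzyl ethers under neutral conditions leaves the acid-labile interflavan bond and all five stereocentres untouched.

**Compound list**

1 | 1,3,5-trifluorobenzene | Fc1cc(F)cc(F)c1 | starting material
2 | 1,3-bis(benzyloxy)-5-fluorobenzene | Fc1cc(OCc2ccccc2)cc(OCc2ccccc2)c1 | intermediate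
3 | 2,4-bis(benzyloxy)-6-fluorobenzaldehyde | O=Cc1c(F)cc(OCc2ccccc2)cc1OCc1ccccc1 | intermediate
4 | methyl methylthiomethyl sulfoxide | CS(=O)CSC | starting material
5 | (E)-1,5-bis(benzyloxy)-3-fluoro-2-[2-(methylsulfinyl)-2-(methylthio)ethenyl]benzene | CS(=O)/C(SC)=C/c1c(F)cc(OCc2ccccc2)cc1OCc1ccccc1 | intermediate
6 | 1,5-bis(benzyloxy)-3-fluoro-2-[2-(methylsulfinyl)-2-(methylthio)ethyl]benzene (diastereomer mixture) | CSC(Cc1c(F)cc(OCc2ccccc2)cc1OCc1ccccc1)S(C)=O | intermediate
7 | 3,4-bis(benzyloxy)benzaldehyde | O=Cc1ccc(OCc2ccccc2)c(OCc2ccccc2)c1 | starting material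
8 | potassium carbanion of 6 (not isolated) | [K+].CS[C-](Cc1c(F)cc(OCc2ccccc2)cc1OCc1ccccc1)S(C)=O | intermediate
9 | potassium alkoxide adduct of 8 and 7 (not isolated, diastereomer mixture) | [K+].[O-]C(c1ccc(OCc2ccccc2)c(OCc2ccccc2)c1)C(SC)(S(C)=O)Cc1c(F)cc(OCc2ccccc2)cc1OCc1ccccc1 | intermediate
10 | 5,7-bis(benzyloxy)-2-[3,4-bis(benzyloxy)phenyl]-3-(methylsulfinyl)-3-(methylthio)chromane (racemic diastereomer mixture) | CSC1(S(C)=O)Cc2c(OCc3ccccc3)cc(OCc3ccccc3)cc2OC1c1ccc(OCc2ccccc2)c(OCc2ccccc2)c1 | intermediate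
11 | rac-5,7-bis(benzyloxy)-2-[3,4-bis(benzyloxy)phenyl]chroman-3-one | O=C1Cc2c(OCc3ccccc3)cc(OCc3ccccc3)cc2OC1c1ccc(OCc2ccccc2)c(OCc2ccccc2)c1 | intermediate
12 | (2R,3R)-5,7-bis(benzyloxy)-2-[3,4-bis(benzyloxy)phenyl]chroman-3-ol | O[C@@H]1Cc2c(OCc3ccccc3)cc(OCc3ccccc3)cc2O[C@@H]1c1ccc(OCc2ccccc2)c(OCc2ccccc2)c1 | intermediate
13 | (+)-gallocatechin, (2R,3S)-2-(3,4,5-trihydroxyphenyl)chromane-3,5,7-triol | O[C@H]1Cc2c(O)cc(O)cc2O[C@@H]1c1cc(O)c(O)c(O)c1 | starting material
14 | (2R,3S)-5,7-bis(benzyloxy)-2-[3,4,5-tris(benzyloxy)phenyl]chroman-3-ol | O[C@H]1Cc2c(OCc3ccccc3)cc(OCc3ccccc3)cc2O[C@@H]1c1cc(OCc2ccccc2)c(OCc2ccccc2)c(OCc2ccccc2)c1 | intermediate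
15 | (2R,3S,4S)-5,7-bis(benzyloxy)-4-(2-ethoxyethoxy)-2-[3,4,5-tris(benzyloxy)phenyl]chroman-3-ol | C(c1ccccc1)Oc1cc(OCc3ccccc3)c2c(c1)O[C@H](c1cc(OCc3ccccc3)c(OCc3ccccc3)c(OCc3ccccc3)c1)[C@@H](O)[C@H]2OCCOCC | intermediate
16 | nona-O-benzyl gallocatechin-(4α→8)-epicatechin | C(c1ccccc1)Oc1cc(OCc3ccccc3)c2c(c1)O[C@H](c1cc(OCc3ccccc3)c(OCc3ccccc3)c(OCc3ccccc3)c1)[C@@H](O)[C@@H]2c1c(OCc3ccccc3)cc(OCc3ccccc3)c2c1O[C@H](c1ccc(OCc3ccccc3)c(OCc3ccccc3)c1)[C@H](O)C2 | intermediate
17 | gallocatechin-(4α→8)-epicatechin | Oc1cc(O)c2c(c1)O[C@H](c1cc(O)c(O)c(O)c1)[C@@H](O)[C@@H]2c1c(O)cc(O)c2c1O[C@H](c1ccc(O)c(O)c1)[C@H](O)C2 | target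

**Totals.** Total step count: 11. Longest linear sequence: 9 steps (steps 1–7, 10, 11).

**Steps most likely to fail**

Step 5. What may go wrong: the alkoxide adduct reverts to carbanion and aldehyde, or the α-thio sulfoxide eliminates methanesulfenate, faster than fluoride is displaced at the temperature the ring closure needs. Fallback (stepwise, with a dithioacetal that resists fragmentation), setting out from 6 and 7: 6 is deprotonated with LiN(i-Pr)2 in THF at −78 °C, 7 is added and the mixture is quenched cold with acetic acid to give the β-hydroxy dithioacetal S-oxide F1. SmI2 in THF/HMPA at room temperature removes the sulfoxide oxygen to give the hydroxy bis(methylthio) acetal F2, whose alkoxide can no longer expel a well-stabilised carbanion. KH in THF/DMPU at 60 °C then closes ring C by the same fluoride displacement to the cyclic bis(methylthio) ketal F3. MeI with CaCO3 in aqueous MeCN hydrolyses F3 to ketone 11, where the route is rejoined.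

Step 7. What may go wrong: enolisation at C2 is slower than hydride transfer, or the catalyst discriminates the two ketone enantiomers poorly, so the cis-alcohol forms with low enantiomeric purity. Fallback (substrate-controlled reduction and classical resolution), setting out from 11: LiBH(s-Bu)3 in THF at −78 °C delivers hydride anti to the C2 aryl group and should give the racemic cis-alcohol, a 1:1 mixture of 12 and its (2S,3S) enantiomer F4. Esterification with (S)-2-methoxy-2-phenylacetic acid (DCC, DMAP, CH2Cl2) gives the diastereomeric esters, the (2R,3R) ester F5 and the (2S,3S) ester F6, which are separated by chromatography. LiOH in THF/MeOH/H2O cleaves F5 and returns 12, where the route is rejoined. F6 can be saponified and its alcohol re-oxidised with Dess–Martin periodinane to 11 for recycling.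

Step 10. What may go wrong: attack on the C4 cation from the face cis to the C3 oxygen, or a second alkylation of the dimer by another cation, leading to the 4β isomer or to oligomers. Fallback (neighbouring-group control with equimolar partners), setting out from 15: acetylation (Ac2O, DMAP, pyridine) gives the 3-O-acetate F7. With Yb(OTf)3 in CH2Cl2 the cation is bridged by the acetoxy group on the face of the C3 oxygen, so that 12 (1 equiv) can only enter trans, giving the 3-O-acetyl nonabenzyl dimer F8. K2CO3 in MeOH/THF removes the acetate and gives 16, where the route is rejoined.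

**Further compounds**

F1 | step 5 | 1-[3,4-bis(benzyloxy)phenyl]-3-[2,4-bis(benzyloxy)-6-fluorophenyl]-2-(methylsulfinyl)-2-(methylthio)propan-1-ol (diastereomer mixture) | OC(c1ccc(OCc2ccccc2)c(OCc2ccccc2)c1)C(SC)(S(C)=O)Cc1c(F)cc(OCc2ccccc2)cc1OCc1ccccc1
F2 | step 5 | rac-1-[3,4-bis(benzyloxy)phenyl]-3-[2,4-bis(benzyloxy)-6-fluorophenyl]-2,2-bis(methylthio)propan-1-ol | OC(c1ccc(OCc2ccccc2)c(OCc2ccccc2)c1)C(SC)(SC)Cc1c(F)cc(OCc2ccccc2)cc1OCc1ccccc1
F3 | step 5 | rac-5,7-bis(benzyloxy)-2-[3,4-bis(benzyloxy)phenyl]-3,3-bis(methylthio)chromane | CSC1(SC)Cc2c(OCc3ccccc3)cc(OCc3ccccc3)cc2OC1c1ccc(OCc2ccccc2)c(OCc2ccccc2)c1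
F4 | step 7 | (2S,3S)-5,7-bis(benzyloxy)-2-[3,4-bis(benzyloxy)phenyl]chroman-3-ol | O[C@H]1Cc2c(OCc3ccccc3)cc(OCc3ccccc3)cc2O[C@H]1c1ccc(OCc2ccccc2)c(OCc2ccccc2)c1
F5 | step 7 | (2R,3R)-5,7-bis(benzyloxy)-2-[3,4-bis(benzyloxy)phenyl]chroman-3-yl (S)-2-methoxy-2-phenylacetate | CO[C@H](C(=O)O[C@@H]1Cc2c(OCc3ccccc3)cc(OCc3ccccc3)cc2O[C@@H]1c1ccc(OCc2ccccc2)c(OCc2ccccc2)c1)c1ccccc1
F6 | step 7 | (2S,3S)-5,7-bis(benzyloxy)-2-[3,4-bis(benzyloxy)phenyl]chroman-3-yl (S)-2-methoxy-2-phenylacetate | CO[C@H](C(=O)O[C@H]1Cc2c(OCc3ccccc3)cc(OCc3ccccc3)cc2O[C@H]1c1ccc(OCc2ccccc2)c(OCc2ccccc2)c1)c1ccccc1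
F7 | step 10 | (2R,3S,4S)-5,7-bis(benzyloxy)-4-(2-ethoxyethoxy)-2-[3,4,5-tris(benzyloxy)phenyl]chroman-3-yl acetate | C(c1ccccc1)Oc1cc(OCc3ccccc3)c2c(c1)O[C@H](c1cc(OCc3ccccc3)c(OCc3ccccc3)c(OCc3ccccc3)c1)[C@@H](OC(C)=O)[C@H]2OCCOCC
F8 | step 10 | 3-O-acetyl (upper unit) nona-O-benzyl gallocatechin-(4α→8)-epicatechin | C(c1ccccc1)Oc1cc(OCc3ccccc3)c2c(c1)O[C@H](c1cc(OCc3ccccc3)c(OCc3ccccc3)c(OCc3ccccc3)c1)[C@@H](OC(C)=O)[C@@H]2c1c(OCc3ccccc3)cc(OCc3ccccc3)c2c1O[C@H](c1ccc(OCc3ccccc3)c(OCc3ccccc3)c1)[C@H](O)C2
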